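**Plan**

1. Numbering (abietane): ring A = C1–C5, C10; ring B = C5–C10; ring C = C8, C9, C11–C14; C18 = 4-CH3, C19 = lactone C=O on C4, C20 = OCH2 on C10. "A/B-olide core" below means the trans-decalin with 4α-CH3, 5α-H and the 4β-C19(=O)–O–C20H2-10β bridge.
2. Retrosynthetic cuts: 12-OAc to 12-O-tBu; ring C at C8–C14 and C9–C11, so that C11–C14 become a squarate-derived cyclobutenone and C8=C9 the end of a ring-B dienyl metal; ring A at C3–C4; the lactone ring at C4–C5 and the C19–O ester bond; C10–C1 back to 2-methoxybenzoic acid, whose carboxyl carbon is C20.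
3. Forward order: ring B from the arene by Birch reduction–alkylation (C10–C1), the δ-lactone by Heck closure (C4–C5), ring A by reductive enolate alkylation (C3–C4), and ring C last by a 4→6 ring expansion and oxidation.
4. Stereochemistry: C10 from the pyrrolidine auxiliary in the Birch alkylation; C5 by cis delivery of C4 through the C20 ester tether; C4 by the lactone bridge, which lets the C1–C3 chain reach only the α face. The carbinol centre made in step 11 is erased, so both epimers converge.
5. Enabling feature: ring C is a fully substituted p-quinone whose C11(=O)–C12(O)–C13(iPr)–C14(=O) array is a squaric acid pattern. Its sixth edge C8=C9 is shared with ring B, where the Δ6 bond makes C9=C8–C7=C6 a diene that can be metalated at C9.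

Key step: step 12

Assumption: the (S)-auxiliary is taken to direct the alkyl iodide to the enolate face that gives the (1R) quaternary centre drawn for 6 (chelated-enolate model for 2-methoxybenzamides); if the sense were opposite, the (R)-auxiliary would be used with no other change.

**Route**

Step 1
Reactants: 1 2-methoxybenzoyl chloride; 2 (S)-2-(methoxymethyl)pyrrolidine
Product: 3 (2-methoxyphenyl)[(2S)-2-(methoxymethyl)pyrrolidin-1-yl]methanone
Conditions: Et3N, CH2Cl2, 0 °C → rt
Reagents that add atoms: none
Why: N-acylation of the secondary amine by the acid chloride (Schotten–Baumann type) should be clean, and the auxiliary stereocentre is not involved.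

Step 2
Reactants: 3 benzamide; 4 1-chloro-3-iodopropane
Product: 6 [(1R)-1-(3-chloropropyl)-2-methoxycyclohexa-2,5-dien-1-yl][(2S)-2-(methoxymethyl)pyrrolidin-1-yl]methanone, via potassium amide enolate 5 (not isolated)
Conditions: K (2.2 equiv), t-BuOH (1.0 equiv), NH3–THF, −78 °C; then 4, −78 °C → rt
Reagents that add atoms: none
Why: Birch reduction of the benzamide should stop at the 1,4-dihydro amide enolate, which is alkylated at the ipso carbon by the iodide end of 4 (auxiliary-controlled Birch reduction–alkylation); C10 is set because the potassium is held by the enolate oxygen, the ring methoxy group and the methoxymethyl arm, so the iodide approaches anti to that arm.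

Step 3
Reactants: 6 diene amide
Product: 7 [(1S)-1-(3-chloropropyl)-2-methoxycyclohexa-2,5-dien-1-yl]methanol
Conditions: LiH2NBH3 (from BH3·NH3 and LDA), THF, 0 → 23 °C; aq. NaHCO3 work-up
Reagents that add atoms: none
Why: lithium amidotrihydroborate reduces tertiary amides, including α-quaternary ones, to primary alcohols with C–N cleavage, which frees the auxiliary and should leave the quaternary centre, the enol ether and the primary chloride untouched.

Step 4
Reactants: 7 neopentyl alcohol; 8 2,3-dibromopropanoyl chloride
Product: 10 [(1S)-1-(3-chloropropyl)-2-methoxycyclohexa-2,5-dien-1-yl]methyl 2-bromoprop-2-enoate, via 2,3-dibromopropanoate ester 9 (not isolated)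
Conditions: pyridine, CH2Cl2, 0 °C; then Et3N, rt
Reagents that add atoms: none
Why: O-acylation followed by E2 loss of HBr from the 2,3-dibromopropanoate is the standard way to a 2-bromoacrylate, and the basic medium protects the enol ether.

Step 5
Reactants: 10 2-bromoacrylate
Product: 11 α-methylene δ-lactone cis-fused to ring B (C4=CH2; 9-methoxy-6,8-diene; 10α-(3-chloropropyl); 5α-H)
Conditions: Pd(PPh3)4 (10 mol %), 1,2,2,6,6-pentamethylpiperidine, MeCN, 80 °C, high dilution
Reagents that add atoms: none
Why: intramolecular Mizoroki–Heck reaction, in which oxidative addition into C–Br and 6-exo-trig syn-carbopalladation of C5=C6 from the face that carries the C20 tether set C5 (C4 cis to C20, hence 5α-H), and syn β-hydride elimination towards C7 gives the conjugated methoxydiene; the fully substituted enol ether carbon C9 should not compete under halide-bound (neutral) conditions.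

Step 6
Reactants: 11 α-methylene lactone
Product: 13 9-methoxy-6,8-diene of the A/B-olide core, via potassium lactone enolate 12 (not isolated)
Conditions: K-Selectride (1.1 equiv), THF, −78 °C; then DMPU, Bu4NI (cat.), −78 → 40 °C
Reagents that add atoms: none
Why: conjugate hydride addition to the exocyclic methylene turns it into the C18 methyl and gives the lactone enolate, whose intramolecular 6-exo-tet C-alkylation by the chloropropyl chain closes ring A (reductive alkylation); C4 is set because the chain hangs from C10 on the α face and can reach only that face of the enolate, leaving the methyl α and the carbonyl in the β bridge.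

Step 7
Reactants: 13 dienol ether
Product: 14 7-en-9-one of the A/B-olide core
Conditions: 1 M HCl, THF, rt
Reagents that add atoms: water, O
Why: acid hydrolysis of the dienol ether by protonation at C6 and hydration at C9 should give the conjugated enone, the hindered lactone being stable to dilute acid.

Step 8
Reactants: 14 enone
Product: 16 6,8-dien-9-yl trifluoromethanesulfonate of the A/B-olide core, via potassium dienolate 15 (not isolated)
Conditions: KHMDS, THF, −78 °C; then PhNTf2, −78 → 0 °C
Reagents that add atoms: N-phenylbis(trifluoromethanesulfonimide), O=S(=O)(N(c1ccccc1)S(=O)(=O)C(F)(F)F)C(F)(F)F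
Why: C10 is quaternary and the lactone has no α-hydrogen, so the only enolisation open is γ-deprotonation at C6 to the extended dienolate, whose O-sulfonylation gives the 2-triflyloxy-1,3-diene.

Step 9
Reactants: 16 dienyl triflate
Product: 17 9-(trimethylstannyl)-6,8-diene of the A/B-olide core
Conditions: Me3SnSnMe3, Pd(PPh3)4 (5 mol %), LiCl, THF, 65 °C
Reagents that add atoms: hexamethyldistannane, C[Sn](C)(C)[Sn](C)(C)C
Why: palladium-catalysed stannylation of enol triflates (Stille-type) is reliable also next to a quaternary carbon.

Step 10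
Reactants: 18 di-tert-butyl squarate; 19 isopropylmagnesium chloride
Product: 21 3-tert-butoxy-4-isopropylcyclobut-3-ene-1,2-dione, via chloromagnesium alkoxide 20 (not isolated)
Conditions: THF, −78 °C; then (CF3CO)2O, −78 → 0 °C; aq. NaHCO3
Reagents that add atoms: none
Why: 1,2-addition of the Grignard reagent to one squarate carbonyl, then trifluoroacetylation and ionisation of the tertiary carbinol with vinylogous loss of a tert-butyl group, is the standard route to 3-alkoxy-4-alkylcyclobutenediones.

Step 11
Reactants: 17 dienylstannane; 21 cyclobutenedione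
Product: 23 3-tert-butoxy-4-hydroxy-2-isopropyl-4-(A/B-olide-6,8-dien-9-yl)cyclobut-2-en-1-one (both carbinol epimers), via dienyllithium 22 (not isolated)
Conditions: MeLi (1.05 equiv), THF, −78 °C; then 21, −78 °C; aq. NH4Cl
Reagents that add atoms: none
Why: tin–lithium exchange gives the C9 dienyllithium, which adds 1,2 to the carbonyl next to the tert-butoxy-bearing carbon (the other carbonyl is a deactivated vinylogous ester); the neopentyl-type lactone carbonyl without α-hydrogen should survive at −78 °C, and the new carbinol centre needs no control.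

Step 12
Reactants: 23 4-dienyl-4-hydroxycyclobutenone
Product: 27 12-tert-butoxy-11,14-dioxoabieta-6,8,12-trien-19,20-olide, via dienylketene 24 (not isolated), via cyclohexa-2,4-dienone 25 (not isolated), via hydroquinone 26 (not isolated)
Conditions: toluene (degassed), 110 °C; then Ag2O, rt
Reagents that add atoms: none
Why: Heating opens the cyclobutenone by conrotatory 4π ring opening of the C11–C14 bond with the hydroxyl turning outward, which places the C9 dienyl group cis to the ketene in 24; disrotatory 6π electrocyclisation of ketene carbon C14 onto C8 gives 25, enolisation by loss of H-8 gives hydroquinone 26, and Ag2O oxidises it to the quinone. The closest known reaction type is the thermal ring expansion of 4-alkenyl-4-hydroxycyclobutenones to hydroquinones and quinones (Moore rearrangement). Ring C is closed by a thermal 6π electrocyclisation with C8–C14 as the new bond, so the four-membered ring grows by the two carbons C8 and C9. No lasting stereocentre is formed: C8 of 25 is lost on aromatisation and the carbinol carbon C11 of 23 becomes sp2, so both epimers of 23 converge on one product, while C4, C5 and C10 are not touched (a 1,5-hydrogen shift from C5 in the cyclohexadiene is too slow at 110 °C). The regiochemistry (oxygen at C11, C12 and C14, isopropyl at C13) is fixed by the substitution of the cyclobutenone and the site of addition in step 11, and 6π closure is preferred over an 8π closure onto C6 because a C14–C6 bond would bridge ring B. The C6=C7 bond is carried through unchanged and ends in conjugation with the quinone.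

Step 13
Reactants: 27 tert-butoxyquinone
Product: 29 (4S,5R,10R)-12-acetoxy-11,14-dioxoabieta-6,8,12-trien-19,20-olide (CNP0596241.1), via 12-hydroxyquinone 28 (not isolated)
Conditions: TFA, CH2Cl2, 0 °C; concentrate; then Ac2O, pyridine, DMAP (cat.), CH2Cl2, rt
Reagents that add atoms: acetic anhydride, CC(=O)OC(C)=O
Why: acidolysis of the vinylogous tert-butyl ester (loss of isobutene) frees the acidic 12-hydroxyquinone, which is O-acetylated under standard conditions that should not disturb the lactone or C5.

**Compound list**

1 | 2-methoxybenzoyl chloride | COc1ccccc1C(Cl)=O | starting material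
2 | (S)-2-(methoxymethyl)pyrrolidine | COC[C@@H]1CCCN1 | starting material
3 | (2-methoxyphenyl)[(2S)-2-(methoxymethyl)pyrrolidin-1-yl]methanone | COC[C@@H]1CCCN1C(=O)c1ccccc1OC | intermediate
4 | 1-chloro-3-iodopropane | ClCCCI | starting material
5 | potassium amide enolate of the 1,4-dihydrobenzamide | COC[C@@H]1CCCN1C([O-])=C1C=CCC=C1OC.[K+] | intermediate
6 | [(1R)-1-(3-chloropropyl)-2-methoxycyclohexa-2,5-dien-1-yl][(2S)-2-(methoxymethyl)pyrrolidin-1-yl]methanone | COC1=CCC=C[C@@]1(CCCCl)C(=O)N1CCC[C@H]1COC | intermediate
7 | [(1S)-1-(3-chloropropyl)-2-methoxycyclohexa-2,5-dien-1-yl]methanol | COC1=CCC=C[C@@]1(CCCCl)CO | intermediate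
8 | 2,3-dibromopropanoyl chloride | O=C(Cl)C(Br)CBr | starting material
9 | [(1S)-1-(3-chloropropyl)-2-methoxycyclohexa-2,5-dien-1-yl]methyl 2,3-dibromopropanoate (epimers at CHBr) | COC1=CCC=C[C@@]1(CCCCl)COC(=O)C(Br)CBr | intermediate
10 | [(1S)-1-(3-chloropropyl)-2-methoxycyclohexa-2,5-dien-1-yl]methyl 2-bromoprop-2-enoate | COC1=CCC=C[C@@]1(CCCCl)COC(=O)C(Br)=C | intermediate
11 | cis-fused α-methylene δ-lactone: C4=CH2, C19(=O)–O–C20H2 on C10 (β), 9-methoxy-6,8-diene, 10α-(3-chloropropyl), 5α-H | COC1=CC=C[C@H]2C(=C)C(=O)OC[C@@]12CCCCl | intermediate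
12 | potassium enolate of the 4-methyl lactone from 11 | COC1=CC=C[C@H]2C(C)=C([O-])OC[C@@]12CCCCl.[K+] | intermediate
13 | 9-methoxy-6,8-diene of the A/B-olide core (4α-CH3, 5α-H, 19,20-lactone) | COC1=CC=C[C@H]2[C@]3(C)CCC[C@]12COC3=O | intermediate
14 | 7-en-9-one of the A/B-olide core | O=C1C=CC[C@H]2[C@]3(C)CCC[C@]12COC3=O | intermediate
15 | potassium 6,8-dien-9-olate of the A/B-olide core | [O-]C1=CC=C[C@H]2[C@]3(C)CCC[C@]12COC3=O.[K+] | intermediate
16 | 6,8-dien-9-yl trifluoromethanesulfonate of the A/B-olide core | O=S(=O)(OC1=CC=C[C@H]2[C@]3(C)CCC[C@]12COC3=O)C(F)(F)F | intermediate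
17 | 9-(trimethylstannyl)-6,8-diene of the A/B-olide core | C[Sn](C)(C)C1=CC=C[C@H]2[C@]3(C)CCC[C@]12COC3=O | intermediate
18 | di-tert-butyl squarate (3,4-di-tert-butoxycyclobut-3-ene-1,2-dione) | CC(C)(C)OC1=C(OC(C)(C)C)C(=O)C1=O | starting material
19 | isopropylmagnesium chloride | CC(C)[Mg]Cl | starting material
20 | chloromagnesium alkoxide of 2,3-di-tert-butoxy-4-hydroxy-4-isopropylcyclobut-2-en-1-one | CC(C)C1(O[Mg]Cl)C(OC(C)(C)C)=C(OC(C)(C)C)C1=O | intermediate
21 | 3-tert-butoxy-4-isopropylcyclobut-3-ene-1,2-dione | CC(C)C1=C(OC(C)(C)C)C(=O)C1=O | intermediate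
22 | 9-lithio-6,8-diene of the A/B-olide core | [Li]C1=CC=C[C@H]2[C@]3(C)CCC[C@]12COC3=O | intermediate
23 | 3-tert-butoxy-4-hydroxy-2-isopropyl-4-(A/B-olide-6,8-dien-9-yl)cyclobut-2-en-1-one (both carbinol epimers) | CC(C)C1=C(OC(C)(C)C)C(O)(C1=O)C1=CC=C[C@H]2[C@]3(C)CCC[C@]12COC3=O | intermediate
24 | ring-opened dienylketene (C13=C14=O; C11(OH)=C12(OtBu) with C13 cis to C9) | CC(C)C(=C=O)/C(OC(C)(C)C)=C(/O)C1=CC=C[C@H]2[C@]3(C)CCC[C@]12COC3=O | intermediate
25 | cyclohexa-2,4-dienone with ring C closed (C8–H, 14-oxo, 11-enol; C8 epimers) | CC(C)C1=C(OC(C)(C)C)C(O)=C2C(C=C[C@H]3[C@]4(C)CCC[C@]23COC4=O)C1=O | intermediate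
26 | 12-tert-butoxy-11,14-dihydroxyabieta-6,8,11,13-tetraen-19,20-olide (hydroquinone) | CC(C)c1c(O)c2C=C[C@H]3[C@]4(C)CCC[C@]3(COC4=O)c2c(O)c1OC(C)(C)C | intermediate
27 | 12-tert-butoxy-11,14-dioxoabieta-6,8,12-trien-19,20-olide | CC(C)(C)OC1=C(C(C)C)C(=O)C2=C(C1=O)[C@]13CCC[C@](C)(C(=O)OC1)[C@@H]3C=C2 | intermediate
28 | 12-hydroxy-11,14-dioxoabieta-6,8,12-trien-19,20-olide | OC1=C(C(C)C)C(=O)C2=C(C1=O)[C@]13CCC[C@](C)(C(=O)OC1)[C@@H]3C=C2 | intermediate
29 | (4S,5R,10R)-12-acetoxy-11,14-dioxoabieta-6,8,12-trien-19,20-olide (CNP0596241.1) | CC(=O)OC1=C(C(C)C)C(=O)C2=C(C1=O)[C@]13CCC[C@](C)(C(=O)OC1)[C@@H]3C=C2 | target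

**Count and risks**

Total steps: 13. Longest linear sequence: 12 (steps 1–9, 11, 12, 13); step 10 is a one-step branch.

Most likely to fail:

Step 5. The vinylpalladium species may insert into the electron-rich enol ether C8=C9 instead of C5=C6, or palladium hydride may move the exocyclic double bond into conjugation and erase C5. The fallback sets out from 10 and removes the competing alkene before the cyclisation. Mild acid hydrolysis (aq. oxalic acid, THF) of the enol ether should give the β,γ-unsaturated ketone [(1S)-1-(3-chloropropyl)-2-oxocyclohex-5-en-1-yl]methyl 2-bromoprop-2-enoate F1. Heck cyclisation under the same neutral conditions, now with C5=C6 as the only ring alkene, should give the α-methylene lactone 7-en-9-one F2. Re-formation of the dienol ether with trimethyl orthoformate and catalytic TsOH returns to the route at 11.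

Step 11. Methyllithium or the dienyllithium may attack the lactone carbonyl faster than tin–lithium exchange and 1,2-addition occur, or the hindered lithium reagent may be protonated. The fallback sets out from 17 and 21 and avoids organolithium chemistry. Reduction of 21 with LiAlH(Ot-Bu)3 at the more electrophilic carbonyl should give 3-tert-butoxy-4-hydroxy-2-isopropylcyclobut-2-en-1-one F3, and MsCl/Et3N then LiCl the 4-chlorocyclobutenone F4. Stille coupling of F4 with 17 (Pd2(dba)3, tri(2-furyl)phosphine, dioxane, 50 °C) should give the 4-dienylcyclobutenone F5, which on heating to 100 °C ring-expands in the same way to the 14-phenol F6 (H at C11). Oxidation of F6 with O2 and catalytic salcomine to the p-quinone comes back to the route at 27.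

Step 6. The lactone enolate may be protonated or may condense with a second lactone before the slow displacement of chloride closes ring A. The fallback sets out from 11 and separates the two events. Conjugate reduction with NaBH4 in MeOH should give the 4-methyl lactone F7 (C4 epimers, both usable), and Finkelstein exchange (NaI, acetone, reflux) the iodide F8. Enolisation of F8 with KHMDS in THF/DMPU at −78 → 0 °C and 6-exo-tet alkylation returns to the route at 13.

**Further compounds**

F1 | step 5 | [(1S)-1-(3-chloropropyl)-2-oxocyclohex-5-en-1-yl]methyl 2-bromoprop-2-enoate | O=C1CCC=C[C@@]1(CCCCl)COC(=O)C(Br)=C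
F2 | step 5 | cis-fused α-methylene δ-lactone 7-en-9-one with 10α-(3-chloropropyl) and 5α-H | O=C1CC=C[C@H]2C(=C)C(=O)OC[C@@]12CCCCl
F3 | step 11 | 3-tert-butoxy-4-hydroxy-2-isopropylcyclobut-2-en-1-one | CC(C)C1=C(OC(C)(C)C)C(O)C1=O
F4 | step 11 | 3-tert-butoxy-4-chloro-2-isopropylcyclobut-2-en-1-one | CC(C)C1=C(OC(C)(C)C)C(Cl)C1=O
F5 | step 11 | 3-tert-butoxy-2-isopropyl-4-(A/B-olide-6,8-dien-9-yl)cyclobut-2-en-1-one | CC(C)C1=C(OC(C)(C)C)C(C1=O)C1=CC=C[C@H]2[C@]3(C)CCC[C@]12COC3=O
F6 | step 11 | 12-tert-butoxy-14-hydroxyabieta-6,8,11,13-tetraen-19,20-olide | CC(C)c1c(O)c2C=C[C@H]3[C@]4(C)CCC[C@]3(COC4=O)c2cc1OC(C)(C)C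
F7 | step 6 | cis-fused 4-methyl δ-lactone with 9-methoxy-6,8-diene and 10α-(3-chloropropyl) (C4 epimers) | COC1=CC=C[C@H]2C(C)C(=O)OC[C@@]12CCCCl
F8 | step 6 | cis-fused 4-methyl δ-lactone with 9-methoxy-6,8-diene and 10α-(3-iodopropyl) (C4 epimers) | COC1=CC=C[C@H]2C(C)C(=O)OC[C@@]12CCCI
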